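**Strategy.** The pyran ring is cut at its two bonds to the benzene ring, C4–C4a and O1–C8a (chromene numbering; primes for the cyclohexene), so that the complete terpenoid half arrives as one enantiopure (Z)-γ-hydroxyalkenylboronate and the arene arrives dearomatised, as the p-quinone monoketal of 6-iodo-2,3,4-trimethoxyphenol. The key step exploits the para relation of C5–OH and C8–OMe in ring A: in the monoketal the α-iodoenone carbon is C4a and the enone β-carbon is C8a. Suzuki coupling, 6-endo oxa-Michael addition and loss of methanol then make both bonds, close the pyran and rebuild the arene with a free C5 phenol. C2 comes from a lithiation–borylation, C1' from a radical addition, C2' from an auxiliary Diels–Alder reaction.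

Key step: step 11

Remark: 2,3,4-trimethoxyphenol is taken as purchasable, and borylation of the lithiated propargylic carbamate is taken to proceed with retention, as for other secondary carbamates with pinacol boronates.

Step 1
Reactants: 1 (4R)-4-benzyl-1,3-oxazolidin-2-one; 2 acryloyl chloride
Product: 4 (4R)-3-acryloyl-4-benzyl-1,3-oxazolidin-2-one, via N-lithio oxazolidinone 3 (not isolated)
Conditions: n-BuLi, THF, −78 °C; then 2, −78 → 0 °C
Reagents that add atoms: none
Why: N-acylation of the lithium amide of the oxazolidinone with the acid chloride at low temperature should give the acrylimide without polymerisation and without touching the stereocentre.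

Step 2
Reactants: 4 (4R)-3-acryloyl-4-benzyl-1,3-oxazolidin-2-one; 5 (3E)-3-methylpenta-1,3-diene
Product: 6 (4R)-4-benzyl-3-[(1S,2S)-2,3-dimethylcyclohex-3-ene-1-carbonyl]-1,3-oxazolidin-2-one
Conditions: Et2AlCl (1.4 equiv), 5 (excess), CH2Cl2, −78 °C
Reagents that add atoms: none
Why: Auxiliary-controlled, Lewis acid-promoted Diels–Alder reaction in which the aluminium-chelated s-cis acrylimide is attacked endo on the face opposite the benzyl group, the terminal methyl of the diene directs the "ortho" orientation as in (E)-penta-1,3-diene, and endo addition sets the acyl group and the C2' methyl cis with C2' in the S configuration.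

Step 3
Reactants: 6 (4R)-4-benzyl-3-[(1S,2S)-2,3-dimethylcyclohex-3-ene-1-carbonyl]-1,3-oxazolidin-2-one
Product: 8 (1S,2S)-2,3-dimethylcyclohex-3-ene-1-carboxylic acid, via peroxy acid 7 (not isolated)
Conditions: LiOH, H2O2, THF/H2O, 0 °C; then Na2SO3; then HCl
Reagents that add atoms: hydrogen peroxide, OO
Why: Hydroperoxide cleavage of the N-acyl oxazolidinone, in which LiOOH attacks the exocyclic carbonyl and sulfite reduces the peroxy acid, should free the acid without epimerisation and return the auxiliary.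

Step 4
Reactants: 8 (1S,2S)-2,3-dimethylcyclohex-3-ene-1-carboxylic acid
Product: 10 (1S,2R)-1,2,3-trimethylcyclohex-3-ene-1-carboxylic acid, via dilithium enediolate 9 (not isolated)
Conditions: LiN(i-Pr)2 (2.2 equiv), THF, −78 → 0 °C; MeI, −78 → 23 °C; HCl work-up
Reagents that add atoms: iodomethane, CI
Why: Alkylation of the carboxylic acid dianion with iodomethane builds the quaternary carbon, expected anti to the C2' methyl, but the configuration at C1' is of no consequence because this carbon becomes a planar radical in step 5.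

Step 5
Reactants: 10 (1S,2R)-1,2,3-trimethylcyclohex-3-ene-1-carboxylic acid; 11 4,4,5,5-tetramethyl-2-vinyl-1,3,2-dioxaborolane
Product: 12 4,4,5,5-tetramethyl-2-{2-[(1R,2S)-1,2,3-trimethylcyclohex-3-en-1-yl]ethyl}-1,3,2-dioxaborolane
Conditions: Ir[dF(CF3)ppy]2(dtbbpy)PF6 (1 mol%), Cs2CO3 (0.5 equiv), 11 (2 equiv), DMF, blue LEDs, 23 °C
Reagents that add atoms: none
Why: Photoredox decarboxylative Giese-type addition to a vinylboronate, in which the excited iridium photocatalyst oxidises the carboxylate, loss of CO2 gives the tertiary C1' radical, and this adds to 11 anti to the C2' methyl (held pseudoaxial by allylic strain with the C3' methyl and the planar radical centre), so that the chain ends trans to the C2' methyl and the C1' and C2' methyls cis.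

Step 6
Reactants: 13 (2S)-4-(trimethylsilyl)but-3-yn-2-ol
Product: 14 (2S)-4-(trimethylsilyl)but-3-yn-2-yl N,N-diisopropylcarbamate
Conditions: i-Pr2NCOCl, Et3N, CH2Cl2, reflux
Reagents that add atoms: N,N-diisopropylcarbamoyl chloride, CC(C)N(C(C)C)C(Cl)=O
Why: O-carbamoylation of the secondary propargylic alcohol installs the directing and leaving group for lithiation–borylation and leaves the stereocentre untouched.

Step 7
Reactants: 12 4,4,5,5-tetramethyl-2-{2-[(1R,2S)-1,2,3-trimethylcyclohex-3-en-1-yl]ethyl}-1,3,2-dioxaborolane; 14 (2S)-4-(trimethylsilyl)but-3-yn-2-yl N,N-diisopropylcarbamate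
Product: 19 (3R)-3-methyl-5-[(1S,2S)-1,2,3-trimethylcyclohex-3-en-1-yl]pent-1-yn-3-ol, via lithiated carbamate 15 (not isolated), via boronate complex 16 (not isolated), via tertiary boronic ester 17 (not isolated), via silylalkyne carbinol 18 (not isolated)
Conditions: 14, s-BuLi, TMEDA, Et2O, −78 °C; then 12, −78 → 35 °C; then NaOH, H2O2, THF/H2O, 0 °C; then K2CO3, MeOH, 23 °C
Reagents that add atoms: hydrogen peroxide, OO
Why: Lithiation–borylation with 1,2-metallate rearrangement, in which s-BuLi removes the carbinol hydrogen of 14 with retention, the organolithium binds the boron of 12 with retention, the alkyl group migrates from boron to carbon anti to the departing carbamate (inversion), and oxidation of the C–B bond with retention followed by methanolysis of the C–Si bond translates the S configuration of 13 into the R configuration of the future C2.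

Step 8
Reactants: 19 (3R)-3-methyl-5-[(1S,2S)-1,2,3-trimethylcyclohex-3-en-1-yl]pent-1-yn-3-ol
Product: 22 (1Z,3R)-3-methyl-1-(4,4,5,5-tetramethyl-1,3,2-dioxaborolan-2-yl)-5-[(1S,2S)-1,2,3-trimethylcyclohex-3-en-1-yl]pent-1-en-3-ol, via O-boryl alkyne 20 (not isolated), via O-boryl alkenylboronate 21 (not isolated)
Conditions: HBpin (1.0 equiv), Et3N, cyclohexane, 23 °C; then [Rh(cod)Cl]2 (1.5 mol%), P(i-Pr)3 (6 mol%), HBpin (1.0 equiv), 23 °C; MeOH work-up
Reagents that add atoms: pinacolborane, [H]B1OC(C)(C)C(C)(C)O1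
Why: Rhodium-catalysed anti-Markovnikov trans-hydroboration of a terminal alkyne through a rhodium vinylidene should give the (Z)-alkenylboronate, with the hydroxyl masked in the flask as its O-boryl ester and freed again by methanol, and the carbinol centre is not involved.

Step 9
Reactants: 23 2,3,4-trimethoxyphenol
Product: 24 6-iodo-2,3,4-trimethoxyphenol
Conditions: NIS, MeCN, 0 °C, dark
Reagents that add atoms: N-iodosuccinimide, O=C1CCC(=O)N1I
Why: Electrophilic aromatic iodination goes ortho to the free hydroxyl, the strongest director, whose para position is blocked by a methoxy group.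

Step 10
Reactants: 24 6-iodo-2,3,4-trimethoxyphenol
Product: 25 6-iodo-2,3,4,4-tetramethoxycyclohexa-2,5-dien-1-one
Conditions: PhI(OAc)2, MeOH, 0 °C
Reagents that add atoms: methanol, CO
Why: Oxidative dearomatisation of a p-methoxyphenol with a hypervalent iodine reagent in methanol traps the phenoxenium ion at the para carbon and gives the p-quinone monoketal, which places the iodine on the enone α-carbon (future C4a) and a hydrogen on the enone β-carbon (future C8a).

Step 11
Reactants: 22 (1Z,3R)-3-methyl-1-(4,4,5,5-tetramethyl-1,3,2-dioxaborolan-2-yl)-5-[(1S,2S)-1,2,3-trimethylcyclohex-3-en-1-yl]pent-1-en-3-ol; 25 6-iodo-2,3,4,4-tetramethoxycyclohexa-2,5-dien-1-one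
Product: 28 (2R)-6,7,8-trimethoxy-2-methyl-2-{2-[(1S,2S)-1,2,3-trimethylcyclohex-3-en-1-yl]ethyl}-2H-chromen-5-ol, via coupled dienone 26 (not isolated), via dihydrochromenone 27 (not isolated)
Conditions: PdCl2(dppf) (5 mol%), Cs2CO3, THF/H2O (20:1), 40 °C, dark; then dry (Na2SO4), CSA (0.2 equiv), CH2Cl2, 0 °C (telescoped, no purification)
Reagents that add atoms: none
Why: Zerovalent palladium inserts into the C–I bond of the α-iodoenone 25, and Suzuki–Miyaura transmetalation with 22 followed by reductive elimination forms C4–C4a with retention of the Z alkene to give dienone 26. The Z geometry holds the tertiary hydroxyl over the enone β-carbon C8a, to which it adds in a 6-endo-trig oxa-Michael closure of the pyran ring (O1–C8a) to give 27. Camphorsulfonic acid then ionises the C8 ketal, methanol leaves and enolisation of the C5 ketone restores ring A with C5–OH free and C8–OMe in place. The closest known reaction types are the Suzuki–Miyaura coupling of α-iodoenones and the conjugate addition of oxygen nucleophiles to p-quinone monoketals followed by aromatisation. No new stereocentre remains: C2 keeps the configuration of 22 because its C–O bond is never broken, and the two transient sp3 ring-fusion carbons of 27 become aromatic. The step needs carbon attachment at C4a and oxygen attachment at C8a only, which the substrate secures by carrying iodine on the only α-carbon without a methoxy group and hydrogen on the only enone β-carbon within reach of the hydroxyl, the other β-carbon being part of a vinylogous ester.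

**Compound list**

1 | (4R)-4-benzyl-1,3-oxazolidin-2-one | O=C1N[C@H](Cc2ccccc2)CO1 | starting material
2 | acryloyl chloride | C=CC(Cl)=O | starting material
3 | lithium (4R)-4-benzyl-2-oxo-1,3-oxazolidin-3-ide | [Li+].O=C1[N-][C@H](Cc2ccccc2)CO1 | intermediate (not isolated)
4 | (4R)-3-acryloyl-4-benzyl-1,3-oxazolidin-2-one | C=CC(=O)N1[C@H](Cc2ccccc2)COC1=O | intermediate
5 | (3E)-3-methylpenta-1,3-diene | C=C/C(C)=C/C | starting material
6 | (4R)-4-benzyl-3-[(1S,2S)-2,3-dimethylcyclohex-3-ene-1-carbonyl]-1,3-oxazolidin-2-one (acyl group and C2 methyl cis) | O=C([C@H]1CCC=C(C)[C@H]1C)N1[C@H](Cc2ccccc2)COC1=O | intermediate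
7 | (1S,2S)-2,3-dimethylcyclohex-3-ene-1-carboperoxoic acid (lithium salt in the flask) | OOC(=O)[C@H]1CCC=C(C)[C@H]1C | intermediate (not isolated)
8 | (1S,2S)-2,3-dimethylcyclohex-3-ene-1-carboxylic acid | OC(=O)[C@H]1CCC=C(C)[C@H]1C | intermediate
9 | dilithium [(2R)-2,3-dimethylcyclohex-3-en-1-ylidene]methanediolate | [Li+].[Li+].[O-]C([O-])=C1CCC=C(C)[C@H]1C | intermediate (not isolated)
10 | (1S,2R)-1,2,3-trimethylcyclohex-3-ene-1-carboxylic acid (carboxyl cis to the C2 methyl; expected major epimer, the C1 epimer serves equally) | OC(=O)[C@@]1(C)CCC=C(C)[C@H]1C | intermediate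
11 | 4,4,5,5-tetramethyl-2-vinyl-1,3,2-dioxaborolane | C=CB1OC(C)(C)C(C)(C)O1 | starting material
12 | 4,4,5,5-tetramethyl-2-{2-[(1R,2S)-1,2,3-trimethylcyclohex-3-en-1-yl]ethyl}-1,3,2-dioxaborolane (ring methyls at C1 and C2 cis) | CC1(C)OB(CC[C@]2(C)CCC=C(C)[C@H]2C)OC1(C)C | intermediate
13 | (2S)-4-(trimethylsilyl)but-3-yn-2-ol | C[C@H](O)C#C[Si](C)(C)C | starting material
14 | (2S)-4-(trimethylsilyl)but-3-yn-2-yl N,N-diisopropylcarbamate | C[C@H](OC(=O)N(C(C)C)C(C)C)C#C[Si](C)(C)C | intermediate
15 | (2S)-2-lithio-4-(trimethylsilyl)but-3-yn-2-yl N,N-diisopropylcarbamate (lithium in place of the carbinol hydrogen) | C[C@]([Li])(OC(=O)N(C(C)C)C(C)C)C#C[Si](C)(C)C | intermediate (not isolated)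
16 | lithium boronate complex of 15 and 12 (boron in place of lithium, retention) | C[C@]([B-]1(CC[C@]2(C)CCC=C(C)[C@H]2C)OC(C)(C)C(C)(C)O1)(OC(=O)N(C(C)C)C(C)C)C#C[Si](C)(C)C.[Li+] | intermediate (not isolated)
17 | 4,4,5,5-tetramethyl-2-{(3S)-3-methyl-1-(trimethylsilyl)-5-[(1S,2S)-1,2,3-trimethylcyclohex-3-en-1-yl]pent-1-yn-3-yl}-1,3,2-dioxaborolane | C[C@@](B1OC(C)(C)C(C)(C)O1)(CC[C@]2(C)CCC=C(C)[C@H]2C)C#C[Si](C)(C)C | intermediate (not isolated)
18 | (3R)-3-methyl-1-(trimethylsilyl)-5-[(1S,2S)-1,2,3-trimethylcyclohex-3-en-1-yl]pent-1-yn-3-ol | C[C@@](O)(CC[C@]1(C)CCC=C(C)[C@H]1C)C#C[Si](C)(C)C | intermediate (not isolated)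
19 | (3R)-3-methyl-5-[(1S,2S)-1,2,3-trimethylcyclohex-3-en-1-yl]pent-1-yn-3-ol | C#C[C@](C)(O)CC[C@]1(C)CCC=C(C)[C@H]1C | intermediate
20 | O-(pinacolboryl) ether of 19 | C#C[C@](C)(OB1OC(C)(C)C(C)(C)O1)CC[C@]2(C)CCC=C(C)[C@H]2C | intermediate (not isolated)
21 | O-(pinacolboryl) ether of 22 | CC1(C)OB(/C=C\[C@](C)(OB2OC(C)(C)C(C)(C)O2)CC[C@]3(C)CCC=C(C)[C@H]3C)OC1(C)C | intermediate (not isolated)
22 | (1Z,3R)-3-methyl-1-(4,4,5,5-tetramethyl-1,3,2-dioxaborolan-2-yl)-5-[(1S,2S)-1,2,3-trimethylcyclohex-3-en-1-yl]pent-1-en-3-ol | CC1(C)OB(/C=C\[C@](C)(O)CC[C@]2(C)CCC=C(C)[C@H]2C)OC1(C)C | intermediate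
23 | 2,3,4-trimethoxyphenol | COc1ccc(O)c(OC)c1OC | starting material
24 | 6-iodo-2,3,4-trimethoxyphenol | COc1cc(I)c(O)c(OC)c1OC | intermediate
25 | 6-iodo-2,3,4,4-tetramethoxycyclohexa-2,5-dien-1-one | COC1=C(OC)C(OC)(OC)C=C(I)C1=O | intermediate
26 | 6-{(1Z,3R)-3-hydroxy-3-methyl-5-[(1S,2S)-1,2,3-trimethylcyclohex-3-en-1-yl]pent-1-en-1-yl}-2,3,4,4-tetramethoxycyclohexa-2,5-dien-1-one | COC1=C(OC)C(OC)(OC)C=C(/C=C\[C@](C)(O)CC[C@]2(C)CCC=C(C)[C@H]2C)C1=O | intermediate (not isolated)
27 | (2R)-6,7,8,8-tetramethoxy-2-methyl-2-{2-[(1S,2S)-1,2,3-trimethylcyclohex-3-en-1-yl]ethyl}-8,8a-dihydro-2H-chromen-5(4aH)-one (ring-fusion carbons not defined) | COC1=C(OC)C(OC)(OC)C2O[C@](C)(CC[C@]3(C)CCC=C(C)[C@H]3C)C=CC2C1=O | intermediate (not isolated)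
28 | (2R)-6,7,8-trimethoxy-2-methyl-2-{2-[(1S,2S)-1,2,3-trimethylcyclohex-3-en-1-yl]ethyl}-2H-chromen-5-ol | COc1c(O)c2c(c(OC)c1OC)O[C@](C)(CC[C@]1(C)CCC=C(C)[C@H]1C)C=C2 | target

Total steps: 11. Longest linear sequence: 8 steps (steps 1, 2, 3, 4, 5, 7, 8, 11).

**Steps most likely to fail**

1. Step 11. The α-iodo quinone monoketal may be consumed by base or palladium (hydrolysis to the quinone, reduction of the C–I bond) faster than it couples, or ring closure may stall before aromatisation. Fallback: the coupling is done on the aromatic iodide and the dearomatisation follows. Suzuki–Miyaura coupling of 22 with iodophenol 24 (Pd(PPh3)4, K2CO3, dioxane/H2O, 60 °C) should give 6-{(1Z,3R)-3-hydroxy-3-methyl-5-[(1S,2S)-1,2,3-trimethylcyclohex-3-en-1-yl]pent-1-en-1-yl}-2,3,4-trimethoxyphenol F1. Oxidation of F1 with PhI(OAc)2 in MeOH at 0 °C should give dienone 26, which with CSA in CH2Cl2 closes to 27 and aromatises. This fallback sets out from 22 and 24 and returns at 28.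

2. Step 5. The radical addition may show poor facial selectivity at C1', or the homoallylic tertiary radical may rearrange before it is trapped. Fallback: the quaternary centre is set by polar alkylation and the carboxyl carbon becomes the C1' methyl. The dianion 9 of acid 8 (LiN(i-Pr)2, THF) is alkylated with oxirane anti to the C2' methyl to give (1R,2R)-1-(2-hydroxyethyl)-2,3-dimethylcyclohex-3-ene-1-carboxylic acid F2, which lactonises with TsOH in toluene to (5R,6R)-6,7-dimethyl-2-oxaspiro[4.5]dec-7-en-1-one F3. Reduction with i-Bu2AlH (toluene, −78 °C) gives (5R,6R)-6,7-dimethyl-2-oxaspiro[4.5]dec-7-en-1-ol F4. Wolff–Kishner reduction (N2H4·H2O, KOH, diethylene glycol, 200 °C) through the hydrazone of (1R,2R)-1-(2-hydroxyethyl)-2,3-dimethylcyclohex-3-ene-1-carbaldehyde F5 gives 2-[(1S,2S)-1,2,3-trimethylcyclohex-3-en-1-yl]ethan-1-ol F6. Iodination (I2, PPh3, imidazole) gives 2-[(1S,2S)-1,2,3-trimethylcyclohex-3-en-1-yl]ethyl iodide F7, and copper-catalysed borylation (CuI, PPh3, LiOMe, B2pin2, DMF) gives the boronate. This fallback sets out from 8 and returns at 12.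

3. Step 7. The lithiated propargylic carbamate may lose its configuration before it is borylated, which would erode C2 and give inseparable diastereomers. Fallback: C2 is set by a Sharpless epoxidation. Acid 10 is added to but-3-en-2-one under the photoredox conditions of step 5 (Giese addition) to give 4-[(1S,2S)-1,2,3-trimethylcyclohex-3-en-1-yl]butan-2-one F8. Horner–Wadsworth–Emmons olefination ((EtO)2P(O)CH2CO2Et, NaH, THF) gives ethyl (2E)-3-methyl-5-[(1S,2S)-1,2,3-trimethylcyclohex-3-en-1-yl]pent-2-enoate F9, and i-Bu2AlH gives (2E)-3-methyl-5-[(1S,2S)-1,2,3-trimethylcyclohex-3-en-1-yl]pent-2-en-1-ol F10. Epoxidation (Ti(Oi-Pr)4, D-(−)-diethyl tartrate, t-BuOOH, 4 Å sieves, CH2Cl2, −20 °C) gives [(2R,3R)-3-methyl-3-{2-[(1S,2S)-1,2,3-trimethylcyclohex-3-en-1-yl]ethyl}oxiran-2-yl]methanol F11. PPh3 and CCl4 give (2S,3R)-2-(chloromethyl)-3-methyl-3-{2-[(1S,2S)-1,2,3-trimethylcyclohex-3-en-1-yl]ethyl}oxirane F12, and n-BuLi (3 equiv, THF, −78 °C) fragments F12 to the tertiary propargylic alcohol with the epoxide C–O bond at the carbinol carbon intact. This fallback sets out from 10 and returns at 19.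

**Further compounds**

F1 | step 11 | 6-{(1Z,3R)-3-hydroxy-3-methyl-5-[(1S,2S)-1,2,3-trimethylcyclohex-3-en-1-yl]pent-1-en-1-yl}-2,3,4-trimethoxyphenol | COc1cc(/C=C\[C@](C)(O)CC[C@]2(C)CCC=C(C)[C@H]2C)c(O)c(OC)c1OC
F2 | step 5 | (1R,2R)-1-(2-hydroxyethyl)-2,3-dimethylcyclohex-3-ene-1-carboxylic acid | OC(=O)[C@@]1(CCO)CCC=C(C)[C@H]1C
F3 | step 5 | (5R,6R)-6,7-dimethyl-2-oxaspiro[4.5]dec-7-en-1-one | O=C1OCC[C@@]12CCC=C(C)[C@H]2C
F4 | step 5 | (5R,6R)-6,7-dimethyl-2-oxaspiro[4.5]dec-7-en-1-ol (anomers) | OC1OCC[C@@]12CCC=C(C)[C@H]2C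
F5 | step 5 | hydrazone of (1R,2R)-1-(2-hydroxyethyl)-2,3-dimethylcyclohex-3-ene-1-carbaldehyde | NN=C[C@@]1(CCO)CCC=C(C)[C@H]1C
F6 | step 5 | 2-[(1S,2S)-1,2,3-trimethylcyclohex-3-en-1-yl]ethan-1-ol | OCC[C@]1(C)CCC=C(C)[C@H]1C
F7 | step 5 | 2-[(1S,2S)-1,2,3-trimethylcyclohex-3-en-1-yl]ethyl iodide | ICC[C@]1(C)CCC=C(C)[C@H]1C
F8 | step 7 | 4-[(1S,2S)-1,2,3-trimethylcyclohex-3-en-1-yl]butan-2-one | CC(=O)CC[C@]1(C)CCC=C(C)[C@H]1C
F9 | step 7 | ethyl (2E)-3-methyl-5-[(1S,2S)-1,2,3-trimethylcyclohex-3-en-1-yl]pent-2-enoate | CCOC(=O)/C=C(\C)CC[C@]1(C)CCC=C(C)[C@H]1C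
F10 | step 7 | (2E)-3-methyl-5-[(1S,2S)-1,2,3-trimethylcyclohex-3-en-1-yl]pent-2-en-1-ol | OC/C=C(\C)CC[C@]1(C)CCC=C(C)[C@H]1C
F11 | step 7 | [(2R,3R)-3-methyl-3-{2-[(1S,2S)-1,2,3-trimethylcyclohex-3-en-1-yl]ethyl}oxiran-2-yl]methanol | OC[C@H]1O[C@]1(C)CC[C@]2(C)CCC=C(C)[C@H]2C
F12 | step 7 | (2S,3R)-2-(chloromethyl)-3-methyl-3-{2-[(1S,2S)-1,2,3-trimethylcyclohex-3-en-1-yl]ethyl}oxirane | ClC[C@H]1O[C@]1(C)CC[C@]2(C)CCC=C(C)[C@H]2C
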